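**Two clocks.** In a one-step world a species answers to a single rate. Our intermediate answers to two: its own use rate, and the rate at which its supply dies away. That supply is the pool of substrate plus dormant form. We want the intermediate at 20 h in each flask.

| flask | substrate | remark | time |
|---|---|---|---|
| midnight | 0.0013 M | run made earlier |  |
| south | 0.0012 M |  | 20 h |
| north-east | 0.0040 M |  | 20 h |
| east | 0.012 M |  | 20 h |
| south-east | 0.030 M |  | 20 h |
| west | 0.10 M |  | 20 h |

- midnight (time / h: intermediate / %, product / %): 1.50: 23.8, 9.0; 3.00: 25.1, 22.9; 5.00: 18.4, 39.3; 6.00: 16.2, 46.3; 8.00: 12.1, 56.7; 10.0: 8.9, 65.0; 12.0: 8.5, 71.2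

(readings scatter by 0.5 percentage points)

- for product the crystals are counted in
- as a solid, counted per litre of solution: crystals
- the numbers in the tables scatter by 0.5 percentage points (one standard deviation)
- candidate steps: substrate <-> dormant form; crystals <-> product; substrate -> intermediate; intermediate -> product
- "hardly changes" means that all values lie within two and a half points (for a concentration: within two and a half percent of the largest)

- [intermediate] at the end for south, north-east, east, south-east, west, in this order
- the course of these numbers from the first flask to the last (rises, then falls / rises all the way / falls all the way / falls, then rises / hardly changes)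

**Two readings.** In the midnight run the pool, which is the charge less intermediate and product, falls from 42.3 % at 5.00 h to 20.3 % at 12.0 h, a tail rate of 0.105 /h. Product gained between 6.00 h and 8.00 h, divided by the mean intermediate there, reads as a use rate of 0.367 /h.

**The rule.** By these readings the intermediate turns over faster than the pool, with 7.34 lifetimes in 20 h against 2.10, so we expect it to forget its start and sink with the pool, a transient equilibrium in the language of decay chains. Its making over its use is then one minus the lag ratio 0.285, defined as tail rate over use rate, and it stands at 0.399 of the pool.

**Our reckoning.** Extending the tail puts the pool at 8.77 % at 20 h, so the intermediate is 3.50 % of the charge: 4.20 × 10⁻⁵ M in south, 0.00350 M in west. The midnight run has a single charge and so does not test the order, and we assume first-order steps. Crystals draw on product, and no candidate step leads from product to intermediate.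

**The forecast.** It gives 4.100 × 10⁻⁵ M, 1.360 × 10⁻⁴ M, 4.100 × 10⁻⁴ M, 0.00102 M, 0.0034 M, rises all the way, slightly below ours in south. Its ground: “I assume first-order steps, so [I] scales with the starting substrate”.

**The flasks.** They give 4.04 × 10⁻⁵ M, 1.35 × 10⁻⁴ M, 4.04 × 10⁻⁴ M, 0.00101 M, 0.00336 M: rises all the way.

    substrate ⇌ dormant form (K = 1.60, k = 0.00640 /min)
    crystals ⇌ product, rate k2*(cs2 - [product]) while solid is left; crystals form when [product] > cs2 (solubility = 0.0640 M, k = 0.0680 /min)
    substrate → intermediate (k = 0.00590 /min)
    intermediate → product (k = 0.00630 /min)

In south at 20.0 h, the half-life of the intermediate by its use, 1.8 h, is short against the 20 h run, and its making stands at 0.741 of its use, where the lag ratio 0.285 read in the midnight run gives 0.715. In west at 20.0 h, with crystals at 22.5 %, that reading gives 0.399 of the pool, and the flask holds intermediate at 3.36 % of the charge over a pool of 9.78 %, which is 0.344.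

(The numbers in the tables were generated by integration for an exercise, and the scatter is random.)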